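## Retrosynthetic overview

1. The target (germacrane numbering) is reached from macrocycle 30 by desilylation and double acetylation of the C14 and side-chain hydroxyls.
2. Key disconnection C9–C10: the ten-membered carbocycle (C1–C10) is closed last, by a nickel-catalysed reductive coupling of two electrophilic carbons in seco-diiodide 29.
3. Enabling feature: C9 is the exocyclic CH2 on lactone carbon C8 (β to the ring oxygen of the five-membered lactone), so it can be a primary iodide on a preformed trans-lactone; C10 is the iodine-bearing sp2 carbon of a (Z)-2-iodoallyl ether (C1=C10–C14–O), so the ring-cis C1=C10 geometry is fixed before cyclisation.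
4. 29 comes from hydroxy ester 24 (acylation at O6; acetonide loss closes the γ-lactone ring first; iodination). 24 is made by an indium Barbier coupling (C6–C7) of aldehyde 12 (C1–C6, C10, C14, C15; C4 from asymmetric epoxidation of geraniol) with bromide 16 (C7–C9, C11–C13; C8 from (R)-glyceraldehyde acetonide).
5. Ring order: γ-lactone (step 19), then the ten-membered ring (step 21); side-chain acid 22 comes from crotonaldehyde.

Key step: step 21

Remark on the chemistry: atom labels follow germacrane numbering (ring C1–C10, lactone carbons C11–C13 on C7, C14 on C10, C15 on C4, O6 and O8 on C6 and C8).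

## Fragment A (steps 1–10): aldehyde 12

Step 1
Reactants: 1 geraniol
Product: 2 (2S,3S)-2,3-epoxygeraniol
Conditions: Ti(OiPr)4 (5 mol %), L-(+)-diethyl tartrate (6 mol %), t-BuOOH, 4 Å MS, CH2Cl2, −20 °C
Reagents that add atoms: tert-butyl hydroperoxide, CC(C)(C)OO
Why: Sharpless asymmetric epoxidation of the allylic alcohol, in which the L-(+)-tartrate catalyst selects the alkene face that gives the (2S,3S)-epoxide and thereby fixes the future C4 carbinol centre.

Step 2
Reactants: 2 (2S,3S)-2,3-epoxygeraniol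
Product: 3 (3S)-3,7-dimethyloct-6-ene-1,3-diol
Conditions: NaAlH2(OCH2CH2OMe)2, THF, 0 °C to rt
Reagents that add atoms: none
Why: Alkoxide-directed hydride opening of a 2,3-epoxy alcohol delivers hydride to C2 and gives the 1,3-diol, leaving the tertiary C–O bond and its configuration untouched.

Step 3
Reactants: 3 (3S)-3,7-dimethyloct-6-ene-1,3-diol
Product: 4 (4S)-2,2,4-trimethyl-4-(4-methylpent-3-en-1-yl)-1,3-dioxane
Conditions: 2,2-dimethoxypropane, PPTS (cat.), CH2Cl2, rt
Reagents that add atoms: 2,2-dimethoxypropane, COC(C)(C)OC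
Why: Acid-catalysed transacetalisation masks both hydroxyls so that the tertiary alcohol cannot form a lactol or add to the enal in steps 4 to 7.

Step 4
Reactants: 4 (4S)-2,2,4-trimethyl-4-(4-methylpent-3-en-1-yl)-1,3-dioxane
Product: 6 3-[(4S)-2,2,4-trimethyl-1,3-dioxan-4-yl]propanal, via ozonide 5 (not isolated)
Conditions: O3, CH2Cl2, −78 °C; then PPh3, −78 °C to rt
Reagents that add atoms: ozone, [O-][O+]=O
Why: Ozonolysis with reductive work-up (Criegee mechanism) cleaves the only alkene and gives the C1 aldehyde.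

Step 5
Reactants: 6 3-[(4S)-2,2,4-trimethyl-1,3-dioxan-4-yl]propanal
Product: 7 (2E)-5-[(4S)-2,2,4-trimethyl-1,3-dioxan-4-yl]pent-2-enal
Conditions: Ph3P=CHCHO, toluene, 70 °C
Reagents that add atoms: (triphenylphosphoranylidene)acetaldehyde, O=CC=P(c1ccccc1)(c1ccccc1)c1ccccc1
Why: Wittig olefination with the stabilised formylmethylene ylide should give the (E)-enal and adds C10 and C14.

Step 6
Reactants: 7 (2E)-5-[(4S)-2,2,4-trimethyl-1,3-dioxan-4-yl]pent-2-enal
Product: 8 (2Z)-2-iodo-5-[(4S)-2,2,4-trimethyl-1,3-dioxan-4-yl]pent-2-enal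
Conditions: I2, K2CO3, DMAP (20 mol %), THF/H2O 1:1, rt
Reagents that add atoms: iodine, II
Why: Amine-mediated α-iodination of the enal (conjugate addition of DMAP, iodination, elimination) should give the (Z)-α-iodoenal, with iodine cis to the chain as required at C1=C10.

Step 7
Reactants: 8 (2Z)-2-iodo-5-[(4S)-2,2,4-trimethyl-1,3-dioxan-4-yl]pent-2-enal
Product: 9 (2Z)-2-iodo-5-[(4S)-2,2,4-trimethyl-1,3-dioxan-4-yl]pent-2-en-1-ol
Conditions: NaBH4, CeCl3·7H2O, MeOH, −40 to 0 °C
Reagents that add atoms: none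
Why: Luche reduction is 1,2-selective and leaves the C–I bond and the alkene geometry intact.

Step 8
Reactants: 9 (2Z)-2-iodo-5-[(4S)-2,2,4-trimethyl-1,3-dioxan-4-yl]pent-2-en-1-ol
Product: 10 tert-butyl({(2Z)-2-iodo-5-[(4S)-2,2,4-trimethyl-1,3-dioxan-4-yl]pent-2-en-1-yl}oxy)diphenylsilane
Conditions: TBDPSCl, imidazole, DMF, rt
Reagents that add atoms: tert-butyl(chloro)diphenylsilane, CC(C)(C)[Si](Cl)(c1ccccc1)c1ccccc1
Why: Standard silylation; the TBDPS ether is chosen because it survives the acidic steps 9 and 19.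

Step 9
Reactants: 10 tert-butyl({(2Z)-2-iodo-5-[(4S)-2,2,4-trimethyl-1,3-dioxan-4-yl]pent-2-en-1-yl}oxy)diphenylsilane
Product: 11 (3S,6Z)-8-[(tert-butyldiphenylsilyl)oxy]-7-iodo-3-methyloct-6-ene-1,3-diol
Conditions: AcOH/H2O 4:1, 40 °C
Reagents that add atoms: none
Why: Mild aqueous acid hydrolyses the dioxane acetonide while the TBDPS ether and the vinyl iodide are stable.

Step 10
Reactants: 11 (3S,6Z)-8-[(tert-butyldiphenylsilyl)oxy]-7-iodo-3-methyloct-6-ene-1,3-diol
Product: 12 (3S,6Z)-8-[(tert-butyldiphenylsilyl)oxy]-3-hydroxy-7-iodo-3-methyloct-6-enal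
Conditions: TEMPO (10 mol %), PhI(OAc)2, CH2Cl2, rt
Reagents that add atoms: none
Why: Oxoammonium oxidation converts only the primary alcohol, and the near-neutral medium avoids retro-aldol or dehydration of the β-hydroxy aldehyde, which is used at once.

## Fragment B (steps 11–12): bromide 16

Step 11
Reactants: 13 (R)-2,2-dimethyl-1,3-dioxolane-4-carbaldehyde; 14 methyl acrylate
Product: 15 methyl 2-{[(4R)-2,2-dimethyl-1,3-dioxolan-4-yl](hydroxy)methyl}prop-2-enoate (carbinol epimers)
Conditions: DABCO (0.5 equiv), dioxane/H2O 1:1, rt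
Reagents that add atoms: none
Why: Morita–Baylis–Hillman reaction; the new carbinol centre is unimportant because it becomes sp2 in step 12, and the dioxolane centre should survive the mild amine catalyst.

Step 12
Reactants: 15 methyl 2-{[(4R)-2,2-dimethyl-1,3-dioxolan-4-yl](hydroxy)methyl}prop-2-enoate
Product: 16 methyl (2Z)-2-(bromomethyl)-3-[(4S)-2,2-dimethyl-1,3-dioxolan-4-yl]prop-2-enoate
Conditions: NBS, Me2S, CH2Cl2, 0 °C to rt
Reagents that add atoms: N-bromosuccinimide, O=C1CCC(=O)N1Br
Why: Corey–Kim-type activation of the allylic alcohol and SN2' attack of bromide should give the (Z)-2-(bromomethyl)alkenoate with the ester trans to the dioxolanyl group.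

## Fragment C (steps 13–16): side-chain acid 22

Step 13
Reactants: 17 (E)-but-2-enal
Product: 18 (2Z)-2-iodobut-2-enal
Conditions: I2, K2CO3, DMAP (20 mol %), THF/H2O 1:1, rt
Reagents that add atoms: iodine, II
Why: The same α-iodination as in step 6 places iodine cis to the methyl group.

Step 14
Reactants: 18 (2Z)-2-iodobut-2-enal
Product: 19 (2Z)-2-iodobut-2-en-1-ol
Conditions: NaBH4, CeCl3·7H2O, MeOH, −40 to 0 °C
Reagents that add atoms: none
Why: Luche 1,2-reduction with retention of alkene geometry.

Step 15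
Reactants: 19 (2Z)-2-iodobut-2-en-1-ol
Product: 20 tert-butyl{[(2Z)-2-iodobut-2-en-1-yl]oxy}diphenylsilane
Conditions: TBDPSCl, imidazole, CH2Cl2, rt
Reagents that add atoms: tert-butyl(chloro)diphenylsilane, CC(C)(C)[Si](Cl)(c1ccccc1)c1ccccc1
Why: Standard silylation of the primary allylic alcohol.

Step 16
Reactants: 20 tert-butyl{[(2Z)-2-iodobut-2-en-1-yl]oxy}diphenylsilane
Product: 22 (2Z)-2-{[(tert-butyldiphenylsilyl)oxy]methyl}but-2-enoic acid, via vinyllithium 21 (not isolated)
Conditions: t-BuLi (2.1 equiv), Et2O, −78 °C; CO2; 1 M HCl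
Reagents that add atoms: carbon dioxide, O=C=O
Why: Iodine–lithium exchange and carboxylation both proceed with retention at the sp2 carbon, so the carboxyl group ends cis to the methyl group (sarracinic acid geometry).

## Assembly and endgame (steps 17–23)

Step 17
Reactants: 12 (3S,6Z)-8-[(tert-butyldiphenylsilyl)oxy]-3-hydroxy-7-iodo-3-methyloct-6-enal; 16 methyl (2Z)-2-(bromomethyl)-3-[(4S)-2,2-dimethyl-1,3-dioxolan-4-yl]prop-2-enoate
Product: 24 methyl (3R,4R,6S,9Z)-11-[(tert-butyldiphenylsilyl)oxy]-3-[(4S)-2,2-dimethyl-1,3-dioxolan-4-yl]-4,6-dihydroxy-10-iodo-6-methyl-2-methylideneundec-9-enoate, via allylindium reagent 23 (not isolated)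
Conditions: indium powder, THF/H2O 1:1, rt
Reagents that add atoms: none
Why: Indium-mediated Barbier allylation at the γ-carbon through a chair (Zimmerman–Traxler) transition state, in which the (Z)-bromide should give the syn relation of the C6 hydroxyl and the C7 substituent, while attack anti to the dioxolane C–O bond (allylic C–H eclipsing the alkene to relieve 1,3-allylic strain) should set C7 relative to C8.

Step 18
Reactants: 24 hydroxy ester from step 17; 22 (2Z)-2-{[(tert-butyldiphenylsilyl)oxy]methyl}but-2-enoic acid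
Product: 26 O6-[(2Z)-2-{[(tert-butyldiphenylsilyl)oxy]methyl}but-2-enoyl] ester of 24, via mixed anhydride 25 (not isolated)
Conditions: 22, 2,4,6-trichlorobenzoyl chloride, Et3N, toluene, rt; then 24, DMAP, toluene, 0 °C to rt
Reagents that add atoms: none
Why: Yamaguchi esterification acylates the secondary carbinol only (the tertiary alcohol is too hindered) and is the usual way to transfer angelate-type (Z)-acids without isomerisation; the ester also blocks O6 from lactonising.

Step 19
Reactants: 26 ester from step 18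
Product: 28 (4R,5S)-5-(hydroxymethyl)-3-methylidene-4-[(1R,3S,6Z)-8-[(tert-butyldiphenylsilyl)oxy]-1-{[(2Z)-2-{[(tert-butyldiphenylsilyl)oxy]methyl}but-2-enoyl]oxy}-3-hydroxy-7-iodo-3-methyloct-6-en-1-yl]oxolan-2-one, via diol 27 (not isolated)
Conditions: AcOH/H2O 4:1, 45 °C; then TsOH·H2O (cat.), CH2Cl2, rt
Reagents that add atoms: none
Why: Hydrolysis of the terminal acetonide frees O8, which closes the five-membered lactone on the methyl ester (5-exo acyl substitution, preferred over the six-membered alternative through the primary hydroxyl), giving the trans-lactone whose centres were set in step 17.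

Step 20
Reactants: 28 hydroxy lactone from step 19
Product: 29 (4R,5S)-5-(iodomethyl) analogue of 28 (seco-diiodide)
Conditions: PPh3, I2, imidazole (premixed), CH2Cl2, 0 °C to rt
Reagents that add atoms: iodine, II
Why: Appel-type iodination converts only the primary alcohol by SN2 displacement of the alkoxyphosphonium ion and leaves the tertiary alcohol.

Step 21
Reactants: 29 seco-diiodide
Product: 30 bis-TBDPS ether of the ten-membered 8,12-olide (target skeleton with silyl ethers at O14 and at the side-chain CH2O)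
Conditions: NiBr2(dme) (30 mol %), 4,4'-di-tert-butyl-2,2'-bipyridine (33 mol %), Mn powder, NaI (0.5 equiv), DMA, 40 °C, slow addition of 29 to 2 mM
Reagents that add atoms: none
Why: Proposed new method: bipyridine-ligated zerovalent nickel (regenerated by Mn) adds oxidatively to the vinyl iodide with retention of the (Z)-geometry, a monovalent nickel species abstracts iodine from the primary alkyl iodide, and the C9 radical is captured at the vinylnickel centre so that C(sp3)–C(sp2) reductive elimination from trivalent nickel forms the C9–C10 bond. The closest known reaction type is the intermolecular nickel-catalysed cross-electrophile coupling of alkenyl halides with primary alkyl halides, which retains alkene geometry and tolerates esters and free alcohols, and the closest known ring closures are Nozaki–Hiyama–Kishi medium-ring cyclisations of vinyl iodides. The ten-membered carbocycle is closed in an endo sense (both C1 and C10 end up in the ring) by radical capture to an eleven-membered nickelacycle followed by ring-contracting reductive elimination. No stereocentre is created: the ring-cis C1=C10 geometry is inherited from the (Z)-iodide and C8 is untouched because only its neighbour C9 becomes a radical. The step needs cyclisation to beat hydrodeiodination and dimerisation (slow addition, high dilution) and radical side paths; in the substrate the β-acyloxy C9 radical should not fragment at a competitive rate, attack on the α-methylene group would be a disfavoured 5-endo closure, no chlorosilane is present to promote reductive conjugate addition, and the silyl ethers keep the allylic C–O bonds from ionising at nickel.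

Step 22
Reactants: 30 bis-TBDPS macrocycle
Product: 31 14-hydroxy and side-chain hydroxymethyl triol (C4, C14 and side-chain OH free)
Conditions: HF·pyridine, pyridine/THF, 0 °C to rt
Reagents that add atoms: none
Why: Fluoride-driven cleavage of both primary silyl ethers under non-basic conditions should spare the α-methylene lactone, the esters and the tertiary alcohol.

Step 23
Reactants: 31 triol
Product: 32 CNP0280960.1
Conditions: Ac2O, pyridine, DMAP (5 mol %), CH2Cl2, 0 °C
Reagents that add atoms: acetic anhydride, CC(=O)OC(C)=O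
Why: DMAP-catalysed acetylation of the two primary allylic alcohols; the tertiary C4 hydroxyl should not react at 0 °C.

## Compound list

1 | geraniol | CC(C)=CCC/C(C)=C/CO | starting material
2 | (2S,3S)-2,3-epoxygeraniol | CC(C)=CCC[C@]1(C)O[C@H]1CO | intermediate
3 | (3S)-3,7-dimethyloct-6-ene-1,3-diol | CC(C)=CCC[C@](C)(O)CCO | intermediate
4 | (4S)-2,2,4-trimethyl-4-(4-methylpent-3-en-1-yl)-1,3-dioxane | CC(C)=CCC[C@@]1(C)CCOC(C)(C)O1 | intermediate
5 | ozonide (1,2,4-trioxolane) of 4 | CC1(C)OOC(CC[C@@]2(C)CCOC(C)(C)O2)O1 | intermediate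
6 | 3-[(4S)-2,2,4-trimethyl-1,3-dioxan-4-yl]propanal | O=CCC[C@@]1(C)CCOC(C)(C)O1 | intermediate
7 | (2E)-5-[(4S)-2,2,4-trimethyl-1,3-dioxan-4-yl]pent-2-enal | O=C/C=C/CC[C@@]1(C)CCOC(C)(C)O1 | intermediate
8 | (2Z)-2-iodo-5-[(4S)-2,2,4-trimethyl-1,3-dioxan-4-yl]pent-2-enal | O=C/C(I)=C/CC[C@@]1(C)CCOC(C)(C)O1 | intermediate
9 | (2Z)-2-iodo-5-[(4S)-2,2,4-trimethyl-1,3-dioxan-4-yl]pent-2-en-1-ol | OC/C(I)=C/CC[C@@]1(C)CCOC(C)(C)O1 | intermediate
10 | TBDPS ether of 9 | CC(C)(C)[Si](c1ccccc1)(c1ccccc1)OC/C(I)=C/CC[C@@]2(C)CCOC(C)(C)O2 | intermediate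
11 | (3S,6Z)-8-[(tert-butyldiphenylsilyl)oxy]-7-iodo-3-methyloct-6-ene-1,3-diol | CC(C)(C)[Si](c1ccccc1)(c1ccccc1)OC/C(I)=C/CC[C@](C)(O)CCO | intermediate
12 | (3S,6Z)-8-[(tert-butyldiphenylsilyl)oxy]-3-hydroxy-7-iodo-3-methyloct-6-enal | CC(C)(C)[Si](c1ccccc1)(c1ccccc1)OC/C(I)=C/CC[C@](C)(O)CC=O | intermediate
13 | (R)-2,2-dimethyl-1,3-dioxolane-4-carbaldehyde | O=C[C@H]1COC(C)(C)O1 | starting material
14 | methyl acrylate | C=CC(=O)OC | starting material
15 | methyl 2-{[(4R)-2,2-dimethyl-1,3-dioxolan-4-yl](hydroxy)methyl}prop-2-enoate, carbinol epimers | C=C(C(=O)OC)C(O)[C@H]1COC(C)(C)O1 | intermediate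
16 | methyl (2Z)-2-(bromomethyl)-3-[(4S)-2,2-dimethyl-1,3-dioxolan-4-yl]prop-2-enoate | COC(=O)/C(CBr)=C/[C@H]1COC(C)(C)O1 | intermediate
17 | (E)-but-2-enal (crotonaldehyde) | C/C=C/C=O | starting material
18 | (2Z)-2-iodobut-2-enal | C/C=C(\I)C=O | intermediate
19 | (2Z)-2-iodobut-2-en-1-ol | C/C=C(\I)CO | intermediate
20 | tert-butyl{[(2Z)-2-iodobut-2-en-1-yl]oxy}diphenylsilane | C/C=C(\I)CO[Si](c1ccccc1)(c1ccccc1)C(C)(C)C | intermediate
21 | (Z)-vinyllithium from 20 | C/C=C(\[Li])CO[Si](c1ccccc1)(c1ccccc1)C(C)(C)C | intermediate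
22 | (2Z)-2-{[(tert-butyldiphenylsilyl)oxy]methyl}but-2-enoic acid | C/C=C(\C(=O)O)CO[Si](c1ccccc1)(c1ccccc1)C(C)(C)C | intermediate
23 | allylindium reagent from 16, drawn as the allylindium dibromide | COC(=O)/C(C[In](Br)Br)=C/[C@H]1COC(C)(C)O1 | intermediate
24 | methyl (3R,4R,6S,9Z)-11-[(tert-butyldiphenylsilyl)oxy]-3-[(4S)-2,2-dimethyl-1,3-dioxolan-4-yl]-4,6-dihydroxy-10-iodo-6-methyl-2-methylideneundec-9-enoate | C=C(C(=O)OC)[C@@H]([C@H]1COC(C)(C)O1)[C@H](O)C[C@@](C)(O)CC/C=C(\I)CO[Si](c2ccccc2)(c2ccccc2)C(C)(C)C | intermediate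
25 | mixed anhydride of 22 with 2,4,6-trichlorobenzoic acid | C/C=C(\C(=O)OC(=O)c1c(Cl)cc(Cl)cc1Cl)CO[Si](c1ccccc1)(c1ccccc1)C(C)(C)C | intermediate
26 | O6-[(2Z)-2-{[(tert-butyldiphenylsilyl)oxy]methyl}but-2-enoyl] ester of 24 | C=C(C(=O)OC)[C@@H]([C@H]1COC(C)(C)O1)[C@H](OC(=O)/C(=C\C)CO[Si](c2ccccc2)(c2ccccc2)C(C)(C)C)C[C@@](C)(O)CC/C=C(\I)CO[Si](c2ccccc2)(c2ccccc2)C(C)(C)C | intermediate
27 | 1,2-diol from 26 after loss of the acetonide | C=C(C(=O)OC)[C@@H]([C@H](O)CO)[C@H](OC(=O)/C(=C\C)CO[Si](c1ccccc1)(c1ccccc1)C(C)(C)C)C[C@@](C)(O)CC/C=C(\I)CO[Si](c1ccccc1)(c1ccccc1)C(C)(C)C | intermediate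
28 | (4R,5S)-5-(hydroxymethyl)-3-methylidene-4-[(1R,3S,6Z)-side chain]oxolan-2-one (trans-lactone, O6 acylated, C4 hydroxyl free) | C=C1C(=O)O[C@H](CO)[C@H]1[C@@H](C[C@@](CC/C=C(/CO[Si](c2ccccc2)(c2ccccc2)C(C)(C)C)I)(C)O)OC(=O)/C(=C\C)CO[Si](c2ccccc2)(c2ccccc2)C(C)(C)C | intermediate
29 | (4R,5S)-5-(iodomethyl) analogue of 28 (seco-diiodide) | C=C1C(=O)O[C@H](CI)[C@H]1[C@@H](C[C@@](CC/C=C(/CO[Si](c2ccccc2)(c2ccccc2)C(C)(C)C)I)(C)O)OC(=O)/C(=C\C)CO[Si](c2ccccc2)(c2ccccc2)C(C)(C)C | intermediate
30 | bis-TBDPS ether of the ten-membered 8,12-olide | C=C1C(=O)O[C@@H]2C/C(CO[Si](c3ccccc3)(c3ccccc3)C(C)(C)C)=C\CC[C@](C)(O)C[C@@H](OC(=O)/C(=C\C)CO[Si](c3ccccc3)(c3ccccc3)C(C)(C)C)[C@@H]12 | intermediate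
31 | triol (C14 and side-chain hydroxymethyl free, C4 hydroxyl free) | C=C1C(=O)O[C@@H]2C/C(CO)=C\CC[C@](C)(O)C[C@@H](OC(=O)/C(=C\C)CO)[C@@H]12 | intermediate
32 | CNP0280960.1 | C=C1C(=O)O[C@@H]2C/C(COC(C)=O)=C\CC[C@](C)(O)C[C@@H](OC(=O)/C(=C\C)COC(C)=O)[C@@H]12 | target

## Step count and risks

Total step count: 23. Longest linear sequence: 17 steps (steps 1–10, then 17–23).

Steps most likely to fail:

Step 21 (proposed new method). The ring closure may lose to hydrodeiodination of either iodide, to intermolecular coupling, or to reductive opening of the lactone by β-elimination of the carboxylate from an alkylnickel species. The fallback uses known chemistry and sets out from 28. Dess–Martin oxidation of the primary alcohol would give the C9 aldehyde F1. An intramolecular Nozaki–Hiyama–Kishi reaction (CrCl2, NiCl2 cat., DMSO/THF, high dilution) would close the same C9–C10 bond and give the macrocyclic C9 allylic alcohol F2 as a mixture of carbinol epimers. Methyl chloroformate and pyridine would give the allylic methyl carbonate F3. Formate hydrogenolysis (Pd(OAc)2, PBu3, HCO2NH4, dioxane) should deliver hydride to the more hindered allyl terminus C9 and return to the route at 30.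

Step 17. The syn selectivity may erode if the allylindium equilibrates in water, facial discrimination by the dioxolane may be poor, and the adduct may lactonise onto O6. The fallback sets out from 16. Palladium-catalysed borylation (Pd2(dba)3, bis(pinacolato)diboron) would give the configurationally defined allylboronate F4. Its Sc(OTf)3-catalysed allylboration of 12 through a closed chair transition state, followed by aqueous work-up, should return to the route at 24.

Step 18. Acyl transfer to the hindered C6 carbinol may be slow enough for base-induced lactonisation of 24 onto O6 and for Z-to-E isomerisation of the activated acid to compete. The fallback forms the lactone first and the ester by activating the alcohol instead of the acid; it sets out from 15 (with 12 and 22).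
- Aqueous trifluoroacetic acid would convert 15 into the hydroxy lactone diol F5.
- Selective silylation (TBSCl, imidazole) would give the primary silyl ether F6.
- PBr3 would give the ring-locked allylic bromide F7 by SN2' substitution.
- Indium-mediated coupling of F7 with 12 should occur anti to the silyloxymethyl group (trans-lactone) and, from the ring-fixed allyl geometry, give the C6-epimeric alcohol F8.
- Mitsunobu esterification of F8 with 22 (PPh3, DIAD) would install the side chain with inversion at C6 and give F9.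
- PPTS in methanol would remove the primary TBS ether and return to the route at 28.

## Further compounds

F1 | step 21 | C9 aldehyde from 28 | C=C1C(=O)O[C@H](C=O)[C@H]1[C@@H](C[C@@](CC/C=C(/CO[Si](c2ccccc2)(c2ccccc2)C(C)(C)C)I)(C)O)OC(=O)/C(=C\C)CO[Si](c2ccccc2)(c2ccccc2)C(C)(C)C
F2 | step 21 | macrocyclic C9 allylic alcohol (C9 epimers) | C=C1C(=O)O[C@@H]2C(O)/C(CO[Si](c3ccccc3)(c3ccccc3)C(C)(C)C)=C\CC[C@](C)(O)C[C@@H](OC(=O)/C(=C\C)CO[Si](c3ccccc3)(c3ccccc3)C(C)(C)C)[C@@H]12
F3 | step 21 | C9 methyl carbonate of F2 | C=C1C(=O)O[C@@H]2C(OC(=O)OC)/C(CO[Si](c3ccccc3)(c3ccccc3)C(C)(C)C)=C\CC[C@](C)(O)C[C@@H](OC(=O)/C(=C\C)CO[Si](c3ccccc3)(c3ccccc3)C(C)(C)C)[C@@H]12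
F4 | step 17 | methyl (2E)-3-[(4S)-2,2-dimethyl-1,3-dioxolan-4-yl]-2-[(4,4,5,5-tetramethyl-1,3,2-dioxaborolan-2-yl)methyl]prop-2-enoate | COC(=O)/C(CB1OC(C)(C)C(C)(C)O1)=C/[C@H]2COC(C)(C)O2
F5 | step 18 | (5R)-4-hydroxy-5-(hydroxymethyl)-3-methylideneoxolan-2-one (C4 epimers) | C=C1C(=O)O[C@H](CO)C1O
F6 | step 18 | primary TBS ether of F5 | C=C1C(=O)O[C@H](CO[Si](C)(C)C(C)(C)C)C1O
F7 | step 18 | (5S)-3-(bromomethyl)-5-{[(tert-butyldimethylsilyl)oxy]methyl}furan-2(5H)-one | BrCC1=C[C@@H](CO[Si](C)(C)C(C)(C)C)OC1=O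
F8 | step 18 | trans-lactone adduct of F7 and 12 with the C6-epimeric free carbinol | C=C1C(=O)O[C@H](CO[Si](C)(C)C(C)(C)C)[C@H]1[C@H](C[C@@](CC/C=C(/CO[Si](c2ccccc2)(c2ccccc2)C(C)(C)C)I)(C)O)O
F9 | step 18 | O9-TBS ether of 28 (Mitsunobu ester, C6 inverted) | C=C1C(=O)O[C@H](CO[Si](C)(C)C(C)(C)C)[C@H]1[C@@H](C[C@@](CC/C=C(/CO[Si](c2ccccc2)(c2ccccc2)C(C)(C)C)I)(C)O)OC(=O)/C(=C\C)CO[Si](c2ccccc2)(c2ccccc2)C(C)(C)C
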